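**Retrosynthetic overview**

1. Target 21 is cut at the exocyclic C=C: aldol addition and E1cB dehydration join the (S)-lactone 8 (ring A, the γ-lactone) to the C17 butenolide aldehyde 17 in the last two steps.
2. Ring A and the only stereocentre come from a proposed palladium-hydride enantioselective hydro-lactonisation of (E)-6-methylhepta-4,6-dienoic acid 7, made from methyl 4-oxobutanoate by boron-Wittig olefination and Suzuki coupling with 2-bromopropene.
3. Aldehyde 17 comes from oxidative cutting of the terminal isopropylidene of butenolide polyene 14 (bromohydrin, epoxide, H5IO6).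
4. Polyene 14 comes from B-alkyl Suzuki coupling of homofarnesyl-9-BBN (from (2E,6E)-farnesol via farnesal and methylenation) with 4-bromofuran-2(5H)-one.
5. Ring order: ring B (the butenolide) is bought intact and attached in step 6; ring A is the only ring formed (step 3); the two halves are joined last.

Assumption: the SMILES is read as the (3E,5S)-lactone with both chain alkenes E. New centres that are later destroyed (C–Br in 15, the epoxide in 16, two aldol centres in 19 and 20) are carried as mixtures.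

**Route**

Step 1
Reactants: 1 methyl 4-oxobutanoate; 2 2,2'-methylenebis(4,4,5,5-tetramethyl-1,3,2-dioxaborolane)
Product: 4 methyl (E)-5-(4,4,5,5-tetramethyl-1,3,2-dioxaborolan-2-yl)pent-4-enoate, via lithiated bis(boronate) 3 (not isolated)
Conditions: n-BuLi, 2,2,6,6-tetramethylpiperidine, THF, 0 °C; then 1, −78 °C to rt
Reagents that add atoms: none
Why: Boron-Wittig olefination: the α-boryl carbanion adds to the aldehyde much faster than to the ester, and syn B–O elimination gives the trans-alkenyl boronate; no stereocentre is formed.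

Step 2
Reactants: 4 methyl (E)-5-(4,4,5,5-tetramethyl-1,3,2-dioxaborolan-2-yl)pent-4-enoate; 5 2-bromopropene
Product: 7 (E)-6-methylhepta-4,6-dienoic acid, via methyl (E)-6-methylhepta-4,6-dienoate 6 (not isolated)
Conditions: Pd(dppf)Cl2·CH2Cl2 (3 mol %), LiOH (aq, 4 equiv), THF, 45 °C, sealed; then 1 M HCl, 0 °C
Reagents that add atoms: lithium hydroxide, [Li+].[OH-]
Why: Suzuki–Miyaura sp2–sp2 coupling keeps the E geometry, and the same aqueous LiOH then saponifies the methyl ester to the acid.

Step 3
Reactants: 7 (E)-6-methylhepta-4,6-dienoic acid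
Product: 8 (5S)-5-(2-methylprop-1-en-1-yl)oxolan-2-one
Conditions: Pd2(dba)3·CHCl3 (2.5 mol %), (S,S)-DACH-phenyl Trost ligand (7.5 mol %), CH2Cl2 (0.05 M), 0 °C to rt
Reagents that add atoms: none
Why: Proposed new method: enantioselective intramolecular hydro-acyloxylation of a 1,3-diene, in which the carboxylic acid O–H adds to zerovalent palladium to give a palladium hydride that inserts the unhindered terminal CH2= of the diene, giving a 1,1-dimethyl η3-allyl palladium carboxylate whose two diastereomeric forms interconvert by η3–η1–η3 slippage through the CMe2 terminus, and the tethered carboxylate then closes 5-exo on the secondary allyl terminus inside the chiral ligand pocket, which forms ring A, leaves the Me2C=CH alkene and sets C5 as S (attack at the tertiary terminus would need a seven-membered ring); the closest known reaction types are palladium-hydride hydroamination and hydroalkoxylation of 1,3-dienes with chiral phosphine ligands and asymmetric allylic substitution by carboxylate nucleophiles with this ligand class.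

Step 4
Reactants: 9 (2E,6E)-farnesol
Product: 10 (2E,6E)-farnesal
Conditions: TEMPO (10 mol %), PhI(OAc)2 (1.1 equiv), CH2Cl2, rt
Reagents that add atoms: none
Why: Oxoammonium (TEMPO) oxidation of the primary allylic alcohol stops at the enal and does not isomerise the 2E alkene.

Step 5
Reactants: 10 (2E,6E)-farnesal
Product: 11 (3E,7E)-4,8,12-trimethyltrideca-1,3,7,11-tetraene
Conditions: Ph3PCH3Br, KOtBu, THF, 0 °C to rt
Reagents that add atoms: methyltriphenylphosphonium bromide, C[P+](c1ccccc1)(c1ccccc1)c1ccccc1.[Br-]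
Why: Wittig methylenation with the non-stabilised ylide turns the enal carbonyl into a vinyl group without touching the existing alkene geometry.

Step 6
Reactants: 11 (3E,7E)-4,8,12-trimethyltrideca-1,3,7,11-tetraene; 12 4-bromofuran-2(5H)-one
Product: 14 4-[(3E,7E)-4,8,12-trimethyltrideca-3,7,11-trien-1-yl]furan-2(5H)-one, via B-homofarnesyl-9-BBN 13 (not isolated)
Conditions: 9-BBN (1.1 equiv), THF, 0 °C to rt; then 12, Pd(dppf)Cl2·CH2Cl2 (5 mol %), AsPh3 (5 mol %), K3PO4 (3 M aq), DMF, rt
Reagents that add atoms: none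
Why: 9-BBN hydroborates only the terminal vinyl carbon (anti-Markovnikov; trisubstituted alkenes are inert), and the primary B-alkyl-9-BBN then undergoes B-alkyl Suzuki–Miyaura coupling with the vinylogous acyl bromide 12, attaching ring B.

Step 7
Reactants: 14 4-[(3E,7E)-4,8,12-trimethyltrideca-3,7,11-trien-1-yl]furan-2(5H)-one
Product: 15 4-[(3E,7E)-11-bromo-12-hydroxy-4,8,12-trimethyltrideca-3,7-dien-1-yl]furan-2(5H)-one (racemic at C–Br)
Conditions: NBS (1.05 equiv), THF/H2O, 0 °C
Reagents that add atoms: N-bromosuccinimide, O=C1CCC(=O)N1Br; water, O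
Why: Bromohydrin formation in highly aqueous THF is selective for the terminal isopropylidene of a folded polyprenyl chain (Markovnikov, OH on the tertiary carbon), and the electron-poor butenolide alkene is inert.

Step 8
Reactants: 15 4-[(3E,7E)-11-bromo-12-hydroxy-4,8,12-trimethyltrideca-3,7-dien-1-yl]furan-2(5H)-one
Product: 16 4-[(3E,7E)-10-(3,3-dimethyloxiran-2-yl)-4,8-dimethyldeca-3,7-dien-1-yl]furan-2(5H)-one (racemic)
Conditions: K2CO3, MeOH, 0 °C
Reagents that add atoms: none
Why: Intramolecular Williamson (SN2) closure of the bromohydrin to the epoxide under mild carbonate base.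

Step 9
Reactants: 16 4-[(3E,7E)-10-(3,3-dimethyloxiran-2-yl)-4,8-dimethyldeca-3,7-dien-1-yl]furan-2(5H)-one
Product: 17 (4E,8E)-4,8-dimethyl-11-(5-oxo-2,5-dihydrofuran-3-yl)undeca-4,8-dienal
Conditions: H5IO6 (1.2 equiv), THF/Et2O, 0 °C
Reagents that add atoms: none
Why: Periodic acid opens the epoxide to the glycol in situ and cleaves it (glycol cleavage) to the aldehyde and acetone without attacking the trisubstituted alkenes.

Step 10
Reactants: 8 (5S)-5-(2-methylprop-1-en-1-yl)oxolan-2-one; 17 (4E,8E)-4,8-dimethyl-11-(5-oxo-2,5-dihydrofuran-3-yl)undeca-4,8-dienal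
Product: 19 (5S)-3-[(4E,8E)-1-hydroxy-4,8-dimethyl-11-(5-oxo-2,5-dihydrofuran-3-yl)undeca-4,8-dien-1-yl]-5-(2-methylprop-1-en-1-yl)oxolan-2-one (diastereomer mixture at the two new centres), via lactone lithium enolate 18 (not isolated)
Conditions: LiN(iPr)2 (1.05 equiv), THF, −78 °C; then 17, −78 °C; AcOH quench
Reagents that add atoms: none
Why: Aldol addition of the lactone lithium enolate to the aldehyde at −78 °C outruns proton transfer from the butenolide; C5 is remote from the enolate and untouched, and the two new centres are removed in the next step.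

Step 11
Reactants: 19 (5S)-3-[(4E,8E)-1-hydroxy-4,8-dimethyl-11-(5-oxo-2,5-dihydrofuran-3-yl)undeca-4,8-dien-1-yl]-5-(2-methylprop-1-en-1-yl)oxolan-2-one
Product: 21 (3E,5S)-3-[(4E,8E)-4,8-dimethyl-11-(5-oxo-2,5-dihydrofuran-3-yl)undeca-4,8-dien-1-ylidene]-5-(2-methylprop-1-en-1-yl)oxolan-2-one, via aldol mesylate 20 (not isolated)
Conditions: MsCl, Et3N, CH2Cl2, 0 °C; then DBU, 0 °C to rt
Reagents that add atoms: none
Why: Mesylation followed by DBU-promoted E1cB elimination gives the thermodynamically favoured E alkylidene lactone (chain anti to the carbonyl) from all aldol diastereomers, and the allylic C5–O stereocentre is not involved.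

**Compound list**

1 | methyl 4-oxobutanoate | COC(=O)CCC=O | starting material
2 | 2,2'-methylenebis(4,4,5,5-tetramethyl-1,3,2-dioxaborolane) | CC1(C)OB(CB2OC(C)(C)C(C)(C)O2)OC1(C)C | starting material
3 | lithiated bis(boronate) (lithium bis(4,4,5,5-tetramethyl-1,3,2-dioxaborolan-2-yl)methanide) | [Li+].CC1(C)OB([CH-]B2OC(C)(C)C(C)(C)O2)OC1(C)C | intermediate
4 | methyl (E)-5-(4,4,5,5-tetramethyl-1,3,2-dioxaborolan-2-yl)pent-4-enoate | COC(=O)CC/C=C/B1OC(C)(C)C(C)(C)O1 | intermediate
5 | 2-bromopropene | CC(Br)=C | starting material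
6 | methyl (E)-6-methylhepta-4,6-dienoate | COC(=O)CC/C=C/C(C)=C | intermediate
7 | (E)-6-methylhepta-4,6-dienoic acid | OC(=O)CC/C=C/C(C)=C | intermediate
8 | (5S)-5-(2-methylprop-1-en-1-yl)oxolan-2-one | CC(C)=C[C@@H]1CCC(=O)O1 | intermediate
9 | (2E,6E)-farnesol | CC(C)=CCC/C(C)=C/CC/C(C)=C/CO | starting material
10 | (2E,6E)-farnesal | CC(C)=CCC/C(C)=C/CC/C(C)=C/C=O | intermediate
11 | (3E,7E)-4,8,12-trimethyltrideca-1,3,7,11-tetraene | CC(C)=CCC/C(C)=C/CC/C(C)=C/C=C | intermediate
12 | 4-bromofuran-2(5H)-one | O=C1C=C(Br)CO1 | starting material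
13 | 9-[(3E,7E)-4,8,12-trimethyltrideca-3,7,11-trien-1-yl]-9-borabicyclo[3.3.1]nonane | CC(C)=CCC/C(C)=C/CC/C(C)=C/CCB1C2CCCC1CCC2 | intermediate
14 | 4-[(3E,7E)-4,8,12-trimethyltrideca-3,7,11-trien-1-yl]furan-2(5H)-one | CC(C)=CCC/C(C)=C/CC/C(C)=C/CCC1=CC(=O)OC1 | intermediate
15 | 4-[(3E,7E)-11-bromo-12-hydroxy-4,8,12-trimethyltrideca-3,7-dien-1-yl]furan-2(5H)-one (racemic) | CC(C)(O)C(Br)CC/C(C)=C/CC/C(C)=C/CCC1=CC(=O)OC1 | intermediate
16 | 4-[(3E,7E)-10-(3,3-dimethyloxiran-2-yl)-4,8-dimethyldeca-3,7-dien-1-yl]furan-2(5H)-one (racemic) | CC1(C)OC1CC/C(C)=C/CC/C(C)=C/CCC1=CC(=O)OC1 | intermediate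
17 | (4E,8E)-4,8-dimethyl-11-(5-oxo-2,5-dihydrofuran-3-yl)undeca-4,8-dienal | O=CCC/C(C)=C/CC/C(C)=C/CCC1=CC(=O)OC1 | intermediate
18 | lithium enolate of lactone 8 | [Li+].CC(C)=C[C@@H]1CC=C([O-])O1 | intermediate
19 | (5S)-3-[(4E,8E)-1-hydroxy-4,8-dimethyl-11-(5-oxo-2,5-dihydrofuran-3-yl)undeca-4,8-dien-1-yl]-5-(2-methylprop-1-en-1-yl)oxolan-2-one | CC(C)=C[C@@H]1CC(C(O)CC/C(C)=C/CC/C(C)=C/CCC2=CC(=O)OC2)C(=O)O1 | intermediate
20 | methanesulfonate of 19 | CC(C)=C[C@@H]1CC(C(OS(C)(=O)=O)CC/C(C)=C/CC/C(C)=C/CCC2=CC(=O)OC2)C(=O)O1 | intermediate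
21 | (3E,5S)-3-[(4E,8E)-4,8-dimethyl-11-(5-oxo-2,5-dihydrofuran-3-yl)undeca-4,8-dien-1-ylidene]-5-(2-methylprop-1-en-1-yl)oxolan-2-one (CNP0237694.1) | CC(C)=C[C@@H]1C/C(=C\CC/C(C)=C/CC/C(C)=C/CCC2=CC(=O)OC2)C(=O)O1 | target

**Count and risks**

Total steps: 11. Longest linear sequence: 8 steps (steps 4 to 11, from farnesol 9); the lactone branch is steps 1 to 3.

Step 3 (proposed new step). The risks are slow palladium-hydride formation from a weak acid, diene dimerisation, loss of ee if zerovalent palladium re-ionises the allylic lactone, and an unknown sense of induction. The run is therefore dilute and cold, stopped at full conversion, and the ligand antipode is used if the first run gives the R lactone. The fallback uses known chemistry, sets out from 1 and comes back at 8. Addition of (2-methylprop-1-en-1-yl)magnesium bromide to 1 (THF, −78 °C, cold AcOH quench) gives racemic methyl 4-hydroxy-6-methylhept-5-enoate F1. Dess–Martin periodinane with NaHCO3 oxidises it to methyl 6-methyl-4-oxohept-5-enoate F2. Corey–Bakshi–Shibata reduction with (R)-2-methyl-CBS-oxazaborolidine and catecholborane (toluene, −78 °C, alkenyl as the large group) gives methyl (4S)-4-hydroxy-6-methylhept-5-enoate F3. Catalytic PPTS in CH2Cl2 at rt closes F3 to 8.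

Step 6 (hydroboration and B-alkyl Suzuki coupling). The risks are incomplete or unselective hydroboration of the diene and hydrolysis of 12 by aqueous base. The fallback builds ring B by metathesis instead of bringing it ready-made; it sets out from 9 and comes back at 14. PBr3 in Et2O at 0 °C gives (2E,6E)-farnesyl bromide F4. Alkylation of the dianion of 2-methylprop-2-en-1-ol (n-BuLi, TMEDA, Et2O) with F4 gives (5E,9E)-6,10,14-trimethyl-2-methylidenepentadeca-5,9,13-trien-1-ol F5. Acryloyl chloride and Et3N give (5E,9E)-6,10,14-trimethyl-2-methylidenepentadeca-5,9,13-trien-1-yl prop-2-enoate F6. Ring-closing metathesis of F6 with second-generation Grubbs catalyst (H2IMes)(PCy3)Cl2Ru=CHPh in CH2Cl2 at 40 °C closes the butenolide and gives 14.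

Step 10 (aldol union). The risk is that the enolate deprotonates or adds to the butenolide of 17, and that DBU later gives E/Z mixtures. The fallback replaces the enolate by a neutral stabilised ylide; it sets out from 8 and comes back at 21, bypassing steps 10 and 11. Enolisation of 8 with LiN(iPr)2 and bromination with CBr4 at −78 °C gives (5S)-3-bromo-5-(2-methylprop-1-en-1-yl)oxolan-2-one F7. PPh3 in refluxing THF gives [(5S)-5-(2-methylprop-1-en-1-yl)-2-oxooxolan-3-yl]triphenylphosphonium bromide F8. Aqueous NaOH gives (5S)-5-(2-methylprop-1-en-1-yl)-3-(triphenyl-λ5-phosphanylidene)oxolan-2-one F9. Wittig reaction of F9 with 17 in toluene at 80 °C gives 21 with E selectivity.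

**Further compounds**

F1 | step 3 | methyl 4-hydroxy-6-methylhept-5-enoate (racemic) | COC(=O)CCC(O)C=C(C)C
F2 | step 3 | methyl 6-methyl-4-oxohept-5-enoate | COC(=O)CCC(=O)C=C(C)C
F3 | step 3 | methyl (4S)-4-hydroxy-6-methylhept-5-enoate | COC(=O)CC[C@H](O)C=C(C)C
F4 | step 6 | (2E,6E)-farnesyl bromide | CC(C)=CCC/C(C)=C/CC/C(C)=C/CBr
F5 | step 6 | (5E,9E)-6,10,14-trimethyl-2-methylidenepentadeca-5,9,13-trien-1-ol | CC(C)=CCC/C(C)=C/CC/C(C)=C/CCC(=C)CO
F6 | step 6 | (5E,9E)-6,10,14-trimethyl-2-methylidenepentadeca-5,9,13-trien-1-yl prop-2-enoate | CC(C)=CCC/C(C)=C/CC/C(C)=C/CCC(=C)COC(=O)C=C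
F7 | step 10 | (5S)-3-bromo-5-(2-methylprop-1-en-1-yl)oxolan-2-one | CC(C)=C[C@@H]1CC(Br)C(=O)O1
F8 | step 10 | [(5S)-5-(2-methylprop-1-en-1-yl)-2-oxooxolan-3-yl]triphenylphosphonium bromide | CC(C)=C[C@@H]1CC([P+](c2ccccc2)(c2ccccc2)c2ccccc2)C(=O)O1.[Br-]
F9 | step 10 | (5S)-5-(2-methylprop-1-en-1-yl)-3-(triphenyl-λ5-phosphanylidene)oxolan-2-one | CC(C)=C[C@@H]1CC(=P(c2ccccc2)(c2ccccc2)c2ccccc2)C(=O)O1
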